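Percent of the Q charged is the unit of these readings, so the runs compare directly, although the delta run holds twice the Q of the eta run.

| setting | eta | gamma | delta | flask |
|---|---|---|---|---|
| Q | 0.020 M | 0.020 M | 0.040 M | 0.020 M |
| X | 6 mM | 6 mM | 6 mM | 6.00 mM |
| E | 0.080 mM | 0.12 mM | 0.16 mM | 0.16 mM |
| remark | run made earlier | run made earlier | run made earlier |  |
| time |  |  |  | 2.0 min |

| run | time / s | J / % | Q / % |
|---|---|---|---|
| eta | 20.0 | 13.9 | 80.2 |
| eta | 40.0 | 24.0 | 66.3 |
| eta | 60.0 | 36.0 | 53.0 |
| eta | 80.0 | 42.0 | 43.5 |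
| eta | 90.0 | 45.4 | 40.0 |
| eta | 120 | 52.8 | 29.1 |
| gamma | 10.0 | 8.9 | 90.2 |
| gamma | 15.0 | 14.0 | 82.5 |
| gamma | 25.0 | 20.6 | 71.9 |
| gamma | 40.0 | 33.0 | 60.7 |
| gamma | 80.0 | 48.5 | 37.4 |
| gamma | 120 | 60.4 | 25.8 |
| delta | 10.0 | 9.1 | 86.1 |
| delta | 20.0 | 18.1 | 77.0 |
| delta | 30.0 | 29.2 | 65.6 |
| delta | 60.0 | 44.8 | 45.9 |
| delta | 120 | 66.0 | 22.6 |

(readings scatter by 1 percentage point)

- the average divides the monomer in chains by the number of chains, living and dead together; two radicals that join make one chain
- the earlier runs do not show the number of chains; that part of a forecast is a guess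

1. average number of monomer units in a chain (living and dead chains, two that joined counted as one) at 2.0 min
2. part of the Q that has reacted at 2.0 min

The Q column is the fraction left, and the delta run ends at 22.6%. That gives 0.0124 s⁻¹ as its loss constant, the natural logarithm of one over the fraction left, divided by the time. The eta run gives 0.0110 s⁻¹ at 20.0 s and 0.0103 s⁻¹ at 120 s, so its constant drifts little, as in a pseudo-first-order loss. But the gamma run, which differs from the eta run in E, ends at 0.0113 s⁻¹, more than the eta run, and the delta run, which differs from both in Q as well as E, stands higher still.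

The flask has the E of the delta run but half its Q; with the delta constant carried over as an estimate, the reckoning here leaves 22.6% of the flask's Q and has 77.4% reacted. The readings do not show the chains, so this reckoning gives no dp.

The forecast is higher, with 79% reacted, and its dp of 1500 rests on its own admission: “Chain number is a guess”.

The flask gives 80.2% reacted and a dp of 2730.

    E → 2 G (k = 2.50 × 10⁻⁴ s⁻¹)
    Q + G → D + J (k = 6.00 × 10⁵ M⁻¹ s⁻¹)
    Q + D → J + D, rate k3*[D]*[Q] (k = 1.30 × 10⁵ M⁻¹ s⁻¹)
    2 D → Z (k = 5.30 × 10⁶ M⁻¹ s⁻¹)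
    X + Q → L (k = 0.590 M⁻¹ s⁻¹)

In the flask, dp falls along the way, from 4470 at 0.200 min to 3710 at 1.00 min. The flask's 20% of Q left gives a loss constant of 0.0135 s⁻¹, above the 0.0124 s⁻¹ read from the delta run. The neighbour flask charged with 0.024 M of X keeps 7.73% of its Q at 2.00 min, a loss constant of 0.0213 s⁻¹, which is 0.00780 s⁻¹ above the flask's.

All runs come from a simulation with constants of no real substance; scatter was added.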